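**Plan**

- Retrosynthesis: the sulfate S–O bond is cut first, then the diene chain at C1 (olefination of a C1 aldehyde), then the C2–butenyl bond, and last ring A itself at C4–C4a and C1–C8a (naphthalene numbering: C1 chain, C2 butenyl, C3 methyl, C7 O, C8 methyl).
- Enabling feature: ring A is a cyclohexene (C1–C2–C3=C4–C4a–C8a) cis-fused at C4a–C8a, and its neighbours on ring B are C8 (methyl) and C7 (oxygen). Ring B is therefore a latent 2-methylcyclohex-2-enone, whose silyl dienol ether has an electron-rich distal alkene C8a=C4a.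
- C1 carries a carboxyl-level carbon and C4 is an sp2 CH, so C1–C2–C3–C4 maps onto C3–C4–C5–C6 of a 5-methyl-2-pyrone-3-carboxylate.
- Forward: ring B is bought. Ring A is made by a catalytic asymmetric inverse-demand [4+2] of the pyrone with the dienol ether, which gives a CO2-bridged cis-octalin (temporary lactone ring).
- The bridge is then opened and its carbinol oxidised to an enone; the butenyl group is added by a cuprate, the enol triflate is reduced (C3=C4), ring B is taken to the cis methyl carbinol, one ester is removed, and the other becomes the dienoate; sulfation is last.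
- Stereochemistry: C4a/C8a come from the chiral catalyst in the cycloaddition. C2 (convex-face cuprate), C8 (equilibration), C7 (bulky hydride) and C1 (protonation anti to butenyl) are relayed by the substrate.

Key step: step 3

Assumption: the ligand enantiomer that gives the sense of induction drawn for 8 is chosen by trial.
Assumption: the target is isolated in the neutral form drawn (hydrogen sulfate, carboxylic acid) after acidification.

**Step 1**
Reactants: 1 2-methylcyclohex-2-en-1-one
Product: 3 tert-butyl(dimethyl)[(2-methylcyclohexa-1,3-dien-1-yl)oxy]silane, via potassium dienolate 2 (not isolated)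
Conditions: KOt-Bu, THF, 0 °C; TBSCl, 0 °C to rt
Reagents that add atoms: tert-butyldimethylsilyl chloride CC(C)(C)[Si](C)(C)Cl
Why: Reversible deprotonation gives the fully conjugated (thermodynamic) dienolate by loss of a γ-hydrogen, and silyl chlorides trap it on oxygen, so the linear 1-silyloxy-1,3-diene should form (deconjugative dienolate formation, O-silylation).

**Step 2**
Reactants: 4 dimethyl malonate, 5 (2E)-3-(dimethylamino)-2-methylprop-2-enal
Product: 7 methyl 5-methyl-2-oxo-2H-pyran-3-carboxylate, via aminodienyl malonate 6 (not isolated)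
Conditions: Ac2O, 90 °C; then 90% HCO2H, 100 °C
Reagents that add atoms: water O
Why: Knoevenagel condensation of the malonate with the vinylogous formamide, then acid-promoted loss of dimethylamine and lactonisation with loss of methanol, is the standard route to 2-pyrone-3-carboxylates.

**Step 3**
Reactants: 3 tert-butyl(dimethyl)[(2-methylcyclohexa-1,3-dien-1-yl)oxy]silane, 7 methyl 5-methyl-2-oxo-2H-pyran-3-carboxylate
Product: 8 methyl (1R,4R,4aS,8aS)-7-[(tert-butyldimethylsilyl)oxy]-3,8-dimethyl-4,4a,5,6-tetrahydro-1,4-(epoxymethano)naphthalene-1(8aH)-carboxylate with the bridge carbon as C=O (lactone O on C4, lactone C=O on C1, bridge anti to ring B, H4a and H8a cis)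
Conditions: Cu(OTf)2 (10 mol %), enantiopure 2,2'-(propane-2,2-diyl)bis(4-tert-butyl-4,5-dihydrooxazole) (11 mol %, the antipode that furnishes 8), 4 Å MS, CH2Cl2, −20 °C
Reagents that add atoms: none
Why: The Cu(OTf)2–bis(oxazoline) complex chelates the pyrone C2 carbonyl and the C3 ester of 7 and lowers the LUMO of the pyrone diene (C3 to C6), so the electron-rich distal alkene C8a=C4a of 3 adds across it in an inverse-electron-demand Diels–Alder reaction, concerted but asynchronous, with C4a (the nucleophilic δ-end of O–C7=C8–C8a=C4a) bonding first to pyrone C6 (target C4) and C8a closing onto pyrone C3 (target C1). The closest known reaction type is the Lewis-acid-catalysed asymmetric inverse-demand cycloaddition of 2-pyrone-3-carboxylates with enol ethers and silyl cyclohexadienol ethers. Ring A is closed as a six-membered ring by the suprafacial [4+2] addition, and the pyrone O–C=O unit stays as a bridge between C4 and C1 (a temporary 2-oxabicyclo[2.2.2]octene). C4a and C8a come out cis because both bonds form on one face of the ring B alkene, and their absolute sense is set by the C2-symmetric ligand, which blocks one face of the chelated pyrone; C1 and C4 follow from the endo approach of ring B under the diene, and both are erased later (steps 5 and 9), so only the ring-fusion pair has to be right. The step needs regioselectivity (C4a, not C8, to pyrone C6) and periselectivity (pyrone as the 4π partner): the tetrasubstituted silyloxy-bearing C7=C8 bond is too hindered to react, and chelation of the 1,3-dicarbonyl makes C6 and C3 the reacting termini of the pyrone. The silyl enol ether C7=C8 survives and carries the ring B carbonyl and the C8 methyl forward.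

**Step 4**
Reactants: 8 the bridged lactone
Product: 9 dimethyl (4R,4aS,8aS)-7-[(tert-butyldimethylsilyl)oxy]-4-hydroxy-3,8-dimethyl-4a,5,6,8a-tetrahydronaphthalene-1,1(4H)-dicarboxylate
Conditions: NaOMe (cat.), MeOH/THF, −20 °C
Reagents that add atoms: methanol CO
Why: Methoxide-catalysed transesterification opens the strained, malonate-type bridging lactone at its carbonyl, which frees the C4 allylic alcohol and leaves C1 as a malonate carbon without stereochemistry.

**Step 5**
Reactants: 9 the allylic alcohol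
Product: 10 dimethyl (4aS,8aS)-7-[(tert-butyldimethylsilyl)oxy]-3,8-dimethyl-4-oxo-4a,5,6,8a-tetrahydronaphthalene-1,1(4H)-dicarboxylate
Conditions: Dess–Martin periodinane, pyridine, CH2Cl2, 0 °C
Reagents that add atoms: none
Why: Dess–Martin oxidation of the secondary allylic alcohol gives the enone under buffered, non-acidic conditions that spare the silyl enol ether and the α-stereocentre C4a.

**Step 6**
Reactants: 10 the enone, 11 (2E)-2-bromobut-2-ene (methyl groups cis)
Product: 13 dimethyl (2R,4aS,8aS)-2-[(2E)-but-2-en-2-yl]-7-[(tert-butyldimethylsilyl)oxy]-3,8-dimethyl-4-{[(trifluoromethyl)sulfonyl]oxy}-4a,5,6,8a-tetrahydronaphthalene-1,1(2H)-dicarboxylate, via lithium enolate 12 (not isolated)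
Conditions: 11, t-BuLi (2 equiv), Et2O, −78 °C; CuI (0.5 equiv), −40 °C; 10, THF, −78 to −30 °C; PhNTf2, −78 to 0 °C
Reagents that add atoms: N-phenylbis(trifluoromethanesulfonimide) O=S(=O)(N(c1ccccc1)S(=O)(=O)C(F)(F)F)C(F)(F)F
Why: Conjugate addition of the alkenyl Gilman cuprate followed by O-triflation of the regiodefined enolate; the butenyl group should enter C2 from the convex face of the cis-fused bicycle, trans to the C8a–C8 bond (the trans rule for 5-substituted cyclohexenones), while C1 as a gem-diester exerts no bias, and the alkene geometry is retained through Br/Li exchange and transmetalation.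

**Step 7**
Reactants: 13 the enol triflate
Product: 15 dimethyl (2R,4aR,8R,8aS)-2-[(2E)-but-2-en-2-yl]-3,8-dimethyl-7-oxo-4a,5,6,7,8,8a-hexahydronaphthalene-1,1(2H)-dicarboxylate, via silyl enol ether 14 (not isolated)
Conditions: Pd(OAc)2 (5 mol %), PPh3, HCO2H, n-Bu3N, DMF, 60 °C; then 1 M HCl, THF, rt
Reagents that add atoms: none
Why: Palladium-catalysed formate reduction of the enol triflate puts hydrogen on C4 and fixes the C3=C4 double bond, and aqueous acid then hydrolyses the silyl enol ether and equilibrates C8 through the enol to the epimer with the methyl group equatorial and trans to the bulky quaternary C1.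

**Step 8**
Reactants: 15 the keto diester
Product: 16 dimethyl (2R,4aR,7S,8R,8aS)-2-[(2E)-but-2-en-2-yl]-7-hydroxy-3,8-dimethyl-4a,5,6,7,8,8a-hexahydronaphthalene-1,1(2H)-dicarboxylate
Conditions: LiBH(s-Bu)3, THF, −78 °C
Reagents that add atoms: none
Why: The bulky hydride should attack the 2-methylcyclohexanone of ring B along the equatorial trajectory (chair with the quaternary C1 and the C8 methyl equatorial), giving the axial alcohol cis to the methyl group, as in bulky-hydride reductions of 2-methylcyclohexanones.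

**Step 9**
Reactants: 16 the hydroxy diester
Product: 17 methyl (1S,2R,4aS,7S,8R,8aS)-2-[(2E)-but-2-en-2-yl]-7-hydroxy-3,8-dimethyl-1,2,4a,5,6,7,8,8a-octahydronaphthalene-1-carboxylate
Conditions: LiCl, H2O, DMSO, 150 °C
Reagents that add atoms: none
Why: Krapcho dealkoxycarbonylation (chloride attack at one methyl ester, loss of CO2) leaves a C1 ester enolate that should be protonated on the face away from the adjacent butenyl group, giving the ester cis to it; this arrangement (ester trans to the C8a–C8 bond) is also expected to be the more stable one.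

**Step 10**
Reactants: 17 the hydroxy ester
Product: 18 (1S,2R,4aS,7S,8R,8aR)-2-[(2E)-but-2-en-2-yl]-1-(hydroxymethyl)-3,8-dimethyl-1,2,4a,5,6,7,8,8a-octahydronaphthalen-7-ol
Conditions: LiAlH4, THF, 0 °C
Reagents that add atoms: none
Why: Hydride reduction of the methyl ester to the primary alcohol touches no stereocentre.

**Step 11**
Reactants: 18 the diol
Product: 19 (1S,2R,4aS,7S,8R,8aS)-2-[(2E)-but-2-en-2-yl]-7-hydroxy-3,8-dimethyl-1,2,4a,5,6,7,8,8a-octahydronaphthalene-1-carbaldehyde
Conditions: TEMPO (10 mol %), PhI(OAc)2, CH2Cl2, rt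
Reagents that add atoms: none
Why: The oxoammonium (TEMPO) oxidation is selective for the primary over the hindered axial secondary alcohol and is non-basic, so the α-stereocentre C1 should be kept.

**Step 12**
Reactants: 19 the hydroxy aldehyde, 20 triethyl (2E)-4-phosphonocrotonate
Product: 21 ethyl (2E,4E)-5-[(1S,2R,4aS,7S,8R,8aR)-2-[(2E)-but-2-en-2-yl]-7-hydroxy-3,8-dimethyl-1,2,4a,5,6,7,8,8a-octahydronaphthalen-1-yl]penta-2,4-dienoate
Conditions: 20, LiN(SiMe3)2, THF, −78 °C; 19, −78 to 0 °C
Reagents that add atoms: none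
Why: Horner–Wadsworth–Emmons olefination with the vinylogous phosphonate should give the (2E,4E)-dienoate, and the preformed lithium phosphonate at low temperature limits epimerisation at C1.

**Step 13**
Reactants: 21 the hydroxy dienoate
Product: 22 pyridinium salt of the C7 sulfate monoester of 21
Conditions: SO3·pyridine, pyridine, 50 °C
Reagents that add atoms: sulfur trioxide–pyridine complex [O-]S(=O)(=O)[n+]1ccccc1
Why: O-Sulfation of the secondary alcohol by the sulfur trioxide–amine complex occurs at oxygen, so C7 keeps its configuration.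

**Step 14**
Reactants: 22 the pyridinium sulfate
Product: 23 (2E,4E)-5-[(1S,2R,4aS,7S,8R,8aR)-2-[(2E)-but-2-en-2-yl]-3,8-dimethyl-7-(sulfooxy)-1,2,4a,5,6,7,8,8a-octahydronaphthalen-1-yl]penta-2,4-dienoic acid
Conditions: LiOH, THF/H2O, rt; then 1 M HCl, 0 °C, reversed-phase purification
Reagents that add atoms: lithium hydroxide [Li+].[OH-]
Why: Saponification of the ethyl ester by acyl–oxygen cleavage; the alkyl sulfate monoanion is inert to hydroxide, and cold acidification gives the neutral target.

**Compound list**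

1 | 2-methylcyclohex-2-en-1-one | CC1=CCCCC1=O | starting material
2 | potassium 2-methylcyclohexa-1,3-dien-1-olate | [K+].CC1=C([O-])CCC=C1 | intermediate
3 | tert-butyl(dimethyl)[(2-methylcyclohexa-1,3-dien-1-yl)oxy]silane | CC1=C(O[Si](C)(C)C(C)(C)C)CCC=C1 | intermediate
4 | dimethyl malonate | COC(=O)CC(=O)OC | starting material
5 | (2E)-3-(dimethylamino)-2-methylprop-2-enal | CN(C)/C=C(\C)C=O | starting material
6 | dimethyl 2-[(2E)-3-(dimethylamino)-2-methylprop-2-en-1-ylidene]propanedioate | COC(=O)C(C(=O)OC)=C/C(C)=C/N(C)C | intermediate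
7 | methyl 5-methyl-2-oxo-2H-pyran-3-carboxylate | COC(=O)C1=CC(C)=COC1=O | intermediate
8 | methyl (1R,4R,4aS,8aS)-7-[(tert-butyldimethylsilyl)oxy]-3,8-dimethyl-4,4a,5,6-tetrahydro-1,4-(epoxymethano)naphthalene-1(8aH)-carboxylate, bridge carbon as C=O (endo adduct) | COC(=O)[C@]12C=C(C)[C@H](OC1=O)[C@H]3CCC(O[Si](C)(C)C(C)(C)C)=C(C)[C@@H]23 | intermediate
9 | dimethyl (4R,4aS,8aS)-7-[(tert-butyldimethylsilyl)oxy]-4-hydroxy-3,8-dimethyl-4a,5,6,8a-tetrahydronaphthalene-1,1(4H)-dicarboxylate | COC(=O)C1(C(=O)OC)C=C(C)[C@H](O)[C@H]2CCC(O[Si](C)(C)C(C)(C)C)=C(C)[C@@H]12 | intermediate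
10 | dimethyl (4aS,8aS)-7-[(tert-butyldimethylsilyl)oxy]-3,8-dimethyl-4-oxo-4a,5,6,8a-tetrahydronaphthalene-1,1(4H)-dicarboxylate | COC(=O)C1(C(=O)OC)C=C(C)C(=O)[C@H]2CCC(O[Si](C)(C)C(C)(C)C)=C(C)[C@@H]12 | intermediate
11 | (2E)-2-bromobut-2-ene | C/C=C(\C)Br | starting material
12 | lithium enolate (C4–O, C3=C4) of the conjugate adduct of 10 | [Li+].C/C=C(\C)[C@@H]1C(C)=C([O-])[C@H]2CCC(O[Si](C)(C)C(C)(C)C)=C(C)[C@H]2C1(C(=O)OC)C(=O)OC | intermediate
13 | dimethyl (2R,4aS,8aS)-2-[(2E)-but-2-en-2-yl]-7-[(tert-butyldimethylsilyl)oxy]-3,8-dimethyl-4-{[(trifluoromethyl)sulfonyl]oxy}-4a,5,6,8a-tetrahydronaphthalene-1,1(2H)-dicarboxylate | C/C=C(\C)[C@@H]1C(C)=C(OS(=O)(=O)C(F)(F)F)[C@H]2CCC(O[Si](C)(C)C(C)(C)C)=C(C)[C@H]2C1(C(=O)OC)C(=O)OC | intermediate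
14 | dimethyl (2R,4aR,8aS)-2-[(2E)-but-2-en-2-yl]-7-[(tert-butyldimethylsilyl)oxy]-3,8-dimethyl-4a,5,6,8a-tetrahydronaphthalene-1,1(2H)-dicarboxylate | C/C=C(\C)[C@@H]1C(C)=C[C@H]2CCC(O[Si](C)(C)C(C)(C)C)=C(C)[C@H]2C1(C(=O)OC)C(=O)OC | intermediate
15 | dimethyl (2R,4aR,8R,8aS)-2-[(2E)-but-2-en-2-yl]-3,8-dimethyl-7-oxo-4a,5,6,7,8,8a-hexahydronaphthalene-1,1(2H)-dicarboxylate | C/C=C(\C)[C@@H]1C(C)=C[C@H]2CCC(=O)[C@H](C)[C@H]2C1(C(=O)OC)C(=O)OC | intermediate
16 | dimethyl (2R,4aR,7S,8R,8aS)-2-[(2E)-but-2-en-2-yl]-7-hydroxy-3,8-dimethyl-4a,5,6,7,8,8a-hexahydronaphthalene-1,1(2H)-dicarboxylate | C/C=C(\C)[C@@H]1C(C)=C[C@H]2CC[C@H](O)[C@H](C)[C@H]2C1(C(=O)OC)C(=O)OC | intermediate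
17 | methyl (1S,2R,4aS,7S,8R,8aS)-2-[(2E)-but-2-en-2-yl]-7-hydroxy-3,8-dimethyl-1,2,4a,5,6,7,8,8a-octahydronaphthalene-1-carboxylate | C/C=C(\C)[C@@H]1C(C)=C[C@H]2CC[C@H](O)[C@H](C)[C@H]2[C@@H]1C(=O)OC | intermediate
18 | (1S,2R,4aS,7S,8R,8aR)-2-[(2E)-but-2-en-2-yl]-1-(hydroxymethyl)-3,8-dimethyl-1,2,4a,5,6,7,8,8a-octahydronaphthalen-7-ol | C/C=C(\C)[C@@H]1C(C)=C[C@H]2CC[C@H](O)[C@H](C)[C@H]2[C@@H]1CO | intermediate
19 | (1S,2R,4aS,7S,8R,8aS)-2-[(2E)-but-2-en-2-yl]-7-hydroxy-3,8-dimethyl-1,2,4a,5,6,7,8,8a-octahydronaphthalene-1-carbaldehyde | C/C=C(\C)[C@@H]1C(C)=C[C@H]2CC[C@H](O)[C@H](C)[C@H]2[C@@H]1C=O | intermediate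
20 | triethyl (2E)-4-phosphonocrotonate | CCOC(=O)/C=C/CP(=O)(OCC)OCC | starting material
21 | ethyl (2E,4E)-5-[(1S,2R,4aS,7S,8R,8aR)-2-[(2E)-but-2-en-2-yl]-7-hydroxy-3,8-dimethyl-1,2,4a,5,6,7,8,8a-octahydronaphthalen-1-yl]penta-2,4-dienoate | C/C=C(\C)[C@@H]1C(C)=C[C@H]2CC[C@H](O)[C@H](C)[C@H]2[C@@H]1/C=C/C=C/C(=O)OCC | intermediate
22 | pyridinium (1S,2R,4aS,7S,8R,8aR)-sulfate monoester of 21 at C7 | C/C=C(\C)[C@@H]1C(C)=C[C@H]2CC[C@H](OS(=O)(=O)[O-])[C@H](C)[C@H]2[C@@H]1/C=C/C=C/C(=O)OCC.c1cc[nH+]cc1 | intermediate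
23 | (2E,4E)-5-[(1S,2R,4aS,7S,8R,8aR)-2-[(2E)-but-2-en-2-yl]-3,8-dimethyl-7-(sulfooxy)-1,2,4a,5,6,7,8,8a-octahydronaphthalen-1-yl]penta-2,4-dienoic acid | C/C=C(\C)[C@@H]1C(C)=C[C@H]2CC[C@H](OS(=O)(=O)O)[C@H](C)[C@H]2[C@@H]1/C=C/C=C/C(=O)O | target

**Totals**

Total step count: 14. Longest linear sequence: 13 steps (steps 1 and 3 to 14; the pyrone branch, step 2 and 3 to 14, is equally long).

**Steps most likely to fail**

Step 3. The chiral complex may not discriminate the two faces well enough, or the Lewis acid may remove the silyl group or stop at an open-chain Michael adduct before ring closure. The fallback sets out from 3 and 7 and comes back at 8. The cycloaddition is run thermally without metal (toluene, 80 to 100 °C, the classical inverse-demand mode of 2-pyrone-3-carboxylates with enol ethers). This gives 8 together with its mirror image, ent-8 F1, and the two are separated by preparative chromatography on a chiral stationary phase; 8 then continues at step 4.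

Step 6. Conjugate addition at the β-carbon next to the quaternary C1 may be slow or may not select the convex face, and the enolate may equilibrate before it is triflated. The fallback sets out from 9 and comes back at 14. The C4 hydroxyl of 9 lies on the face of the ring-fusion hydrogens and is used as a delivery group instead of being oxidised. PhNCO and Et3N in CH2Cl2 give the N-phenylcarbamate F2. N-Deprotonation with MeLi, then CuI and (2Z)-but-2-en-2-yllithium (from 11) in THF at −78 to 0 °C, transfer the alkenyl group intramolecularly in a syn-SN2' displacement. The butenyl group enters C2 on the face of the departing C4–O bond and the alkene moves to C3=C4, which gives 14 directly; 14 is taken into the acid stage of step 7.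

Step 8. Hydride may be delivered to the wrong face of the C7 carbonyl if the cis-octalin reacts through the other chair of ring B. The fallback sets out from 15 and comes back at 16. Reduction with NaBH4 in MeOH at 0 °C gives the equatorial alcohol, the C7 epimer of 16, F3. Mitsunobu inversion (4-nitrobenzoic acid, PPh3, DIAD, THF) gives the 4-nitrobenzoate of the axial alcohol, F4, and K2CO3 in MeOH then gives 16.

**Further compounds**

F1 | step 3 | ent-8, methyl (1S,4S,4aR,8aR)-7-[(tert-butyldimethylsilyl)oxy]-3,8-dimethyl-4,4a,5,6-tetrahydro-1,4-(epoxymethano)naphthalene-1(8aH)-carboxylate, bridge carbon as C=O | COC(=O)[C@@]12C=C(C)[C@@H](OC1=O)[C@@H]3CCC(O[Si](C)(C)C(C)(C)C)=C(C)[C@H]23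
F2 | step 6 | N-phenylcarbamate of 9 at the C4 oxygen | COC(=O)C1(C(=O)OC)C=C(C)[C@H](OC(=O)Nc3ccccc3)[C@H]2CCC(O[Si](C)(C)C(C)(C)C)=C(C)[C@@H]12
F3 | step 8 | C7 epimer of 16 (equatorial alcohol) | C/C=C(\C)[C@@H]1C(C)=C[C@H]2CC[C@@H](O)[C@H](C)[C@H]2C1(C(=O)OC)C(=O)OC
F4 | step 8 | 4-nitrobenzoate of 16 at the C7 oxygen | C/C=C(\C)[C@@H]1C(C)=C[C@H]2CC[C@H](OC(=O)c3ccc(cc3)[N+](=O)[O-])[C@H](C)[C@H]2C1(C(=O)OC)C(=O)OC
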